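**Retrosynthetic overview**

1. The route rests on the C4a–C9a bond, the hub of a [4.3.3]propellane (dihydrofuran, indoline, piperidine). C9a carries N9 and the indolyl carbon C4', and C4a carries the ether oxygen bound to C5'. C9a is therefore the C2 carbonyl of a 3-aryloxyoxindole, and the dihydrofuran ring (O–C4a–C9a–C4'–C5') closes when C4' attacks that activated lactam.
2. Late stage: the gramine arm comes from a Mannich reaction at C3' after detosylation. The piperidine (N2–C1 and N2–C3) comes from double reductive amination of a dialdehyde, made by cleaving a C9a-vinyl/C4a-allyl pair. C9a–C1 comes from vinyl Grignard addition to the C9a=N9 ketimine.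
3. Key disconnection: C4'–C9a, by triflic anhydride activation of the secondary lactam and intramolecular aza-Friedel–Crafts closure.
4. Precursor: the aryl ether comes from SNAr of the (S)-3-allyl-3-hydroxyoxindole alkoxide on 4-fluoro-2-methoxy-1-nitrobenzene, and the indole pyrrole ring from a Bartoli reaction. C4a is set by catalytic asymmetric allylboration of N-tritylisatin.
5. Ring order: oxindole (from isatin), then indole pyrrole ring, then dihydrofuran, then piperidine.

Key step: step 7

Remarks: Atom labels are those of the target's tetrahydro-β-carboline core (C1, N2, C3, C4, C4a, C4b, N9, C9a), with primed labels for the methoxyindole; they are used for all intermediates. The target is (4aS,9aR). In step 2 the catalyst antipode that gives the (S)-carbinol is assumed; the sense of induction would be verified on compound 4 before going on. The trityl group replaces a generic lactam N-protecting group, and the C1 unit is brought in as a vinyl group rather than as nitromethane (reasons under the risk list).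

**Route**

Step 1
Reactants: 1 isatin
Product: 2 1-tritylisatin
Conditions: NaH, DMF, 0 °C; TrCl, rt
Reagents that add atoms: trityl chloride, ClC(c1ccccc1)(c1ccccc1)c1ccccc1
Why: N-alkylation of the isatin sodium salt with the SN1-active trityl chloride should give a base-stable, Grignard-stable and acid-labile N-trityl lactam whose bulk also screens the C2 carbonyl in steps 3 to 5.

Step 2
Reactants: 2 1-tritylisatin; 3 allylboronic acid pinacol ester
Product: 4 (S)-3-allyl-3-hydroxy-1-tritylindolin-2-one
Conditions: chiral valine-derived aminophenol catalyst (cat.), NaOt-Bu (cat.), MeOH, toluene, rt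
Reagents that add atoms: none
Why: Catalytic enantioselective allylboration of the C3 ketone of an N-protected isatin, in which the catalyst-bound allylboron delivers allyl through a closed six-membered transition state to one ketone face, should set the carbinol centre (the future C4a) as S under catalyst control.

Step 3
Reactants: 4 (S)-3-allyl-3-hydroxy-1-tritylindolin-2-one; 5 4-fluoro-2-methoxy-1-nitrobenzene
Product: 6 (S)-3-allyl-3-(3-methoxy-4-nitrophenoxy)-1-tritylindolin-2-one
Conditions: NaH, DMF, 0 °C; then 5, 0 °C → rt
Reagents that add atoms: none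
Why: Nucleophilic aromatic substitution (SNAr) of the fluoride para to the nitro group by the tertiary sodium alkoxide leaves the C3–O bond untouched, so the S configuration is retained.

Step 4
Reactants: 6 (S)-3-allyl-3-(3-methoxy-4-nitrophenoxy)-1-tritylindolin-2-one; 7 vinylmagnesium bromide
Product: 8 (S)-3-allyl-3-[(7-methoxy-1H-indol-5-yl)oxy]-1-tritylindolin-2-one
Conditions: CH2=CHMgBr (3.5 equiv), THF, −45 °C; aq NH4Cl
Reagents that add atoms: none
Why: In the Bartoli indole synthesis the ortho-methoxy nitroarene passes through the nitrosoarene and an N-aryl-O-vinylhydroxylamine whose [3,3]-shift can only reach the unsubstituted ortho carbon, which should give the 7-methoxyindole with the ether at C5' while the trityl-shielded tertiary lactam stays intact at low temperature.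

Step 5
Reactants: 8 (S)-3-allyl-3-[(7-methoxy-1H-indol-5-yl)oxy]-1-tritylindolin-2-one
Product: 9 (S)-3-allyl-3-[(7-methoxy-1-tosylindol-5-yl)oxy]-1-tritylindolin-2-one
Conditions: NaH, THF/DMF, 0 °C; TsCl, rt
Reagents that add atoms: p-toluenesulfonyl chloride, Cc1ccc(S(=O)(=O)Cl)cc1
Why: N-Sulfonylation of the indole sodium salt (the lactam nitrogen is blocked) installs a tosyl group that deactivates N1', C2' and C3' towards triflic anhydride in step 7.

Step 6
Reactants: 9 (S)-3-allyl-3-[(7-methoxy-1-tosylindol-5-yl)oxy]-1-tritylindolin-2-one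
Product: 10 (S)-3-allyl-3-[(7-methoxy-1-tosylindol-5-yl)oxy]indolin-2-one
Conditions: TFA, Et3SiH, CH2Cl2, 0 °C → rt
Reagents that add atoms: none
Why: Acidolytic N-detritylation (SN1 loss of the trityl cation from the protonated anilide, trapped by the silane as triphenylmethane) should free the lactam N–H without alkylating the electron-rich indolyl ether, since the trityl cation is too bulky, and the alkene, the N-tosyl group and the tertiary ether tolerate TFA at room temperature.

Step 7
Reactants: 10 (S)-3-allyl-3-[(7-methoxy-1-tosylindol-5-yl)oxy]indolin-2-one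
Product: 12 (4aS)-4a-allyl C9a=N9 ketimine (benzofuro[3,2-b]indolenine fused through C4'/C5' to the 7'-methoxy-1'-tosylindole), via imidoyl triflate 11 (not isolated)
Conditions: Tf2O (1.1 equiv), 2-ClPyr (2.2 equiv), CH2Cl2, −78 °C → rt; aq NaHCO3
Reagents that add atoms: triflic anhydride, O=S(=O)(OS(=O)(=O)C(F)(F)F)C(F)(F)F (its atoms stay only in intermediate 11)
Why: Triflic anhydride O-sulfonylates the secondary lactam and 2-chloropyridine takes up the N–H proton, giving the 2-triflyloxy-3H-indole 11, which cannot tautomerise to an indole because C4a is quaternary and so stays electrophilic at C9a. The aryl ether carbon C4' attacks C9a from above the lactam plane, and loss of triflate and of the C4' proton should give the C9a=N9 ketimine. The closest known reactions are the Tf2O/2-halopyridine coupling of secondary amides with electron-rich arenes to aromatic ketimines (Bischler–Napieralski-type activation) and the intramolecular Hoesch or Friedel–Crafts closure of aryloxyacetic acid derivatives to benzofuran-3(2H)-ones, of which 12 is the cyclic imine analogue. The dihydrofuran ring (O, C4a, C9a, C4', C5') closes in a 5-exo-trig mode with respect to the C9a=N9 bond. No stereocentre is created, and C4a keeps its S configuration because it has no α-hydrogen and none of its bonds is broken. The step needs C4' over C6' selectivity, which the substrate should supply because C4' is para to the methoxy group whereas C6' lies between the two oxygens and is shielded by the methoxy methyl that the N1' tosyl group pushes towards it.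

Step 8
Reactants: 12 (4aS)-4a-allyl C9a=N9 ketimine; 7 vinylmagnesium bromide
Product: 13 (4aS,9aS)-4a-allyl-9a-vinyl cis-fused benzofuro[3,2-b]indoline (N9–H; 7'-methoxy-1'-tosylindole unit)
Conditions: CH2=CHMgBr (3 equiv), THF, −40 °C → rt (BF3·OEt2 pre-complexation if sluggish); aq NH4Cl
Reagents that add atoms: none
Why: 1,2-Addition of a Grignard reagent to a non-enolisable, ring-strained cyclic ketimine (3H-indole) can only occur on the face of C9a that gives the cis-fused dihydrofuran/indoline bicycle, so the vinyl group should end up syn to the allyl group and C9a is set by the existing C4a centre (substrate control).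

Step 9
Reactants: 13 (4aS,9aS)-4a-allyl-9a-vinyl cis-fused benzofuro[3,2-b]indoline
Product: 15 (4aS,9aS)-9a-formyl-4a-(2-oxoethyl) dialdehyde, via tetraol 14 (not isolated)
Conditions: OsO4 (cat.), NMO, acetone/H2O, rt; then NaIO4, THF/pH 7 buffer, 0 °C
Reagents that add atoms: N-methylmorpholine N-oxide, C[N+]1([O-])CCOCC1; water, O (oxygen delivered through catalytic osmium tetroxide, O=[Os](=O)(=O)=O)
Why: Upjohn dihydroxylation of the two monosubstituted alkenes followed by periodate glycol cleavage (Lemieux–Johnson sequence) should excise both terminal carbons, because terminal alkenes are osmylated much faster than the electron-poor C2'=C3' bond of the N-tosylindole and the hindered N-aryl amine N9 is a poor partner for periodate.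

Step 10
Reactants: 15 (4aS,9aS)-9a-formyl-4a-(2-oxoethyl) dialdehyde
Product: 16 (4aS,9aR)-N1'-tosyl hexacycle (the target lacking the C3' dimethylaminomethyl group and carrying tosyl on N1')
Conditions: MeNH2 (2 M in THF), AcOH, NaBH(OAc)3, DCE, 0 °C → rt
Reagents that add atoms: methylamine, CN
Why: Double reductive amination of the 1,5-dialdehyde with methylamine (iminium formation and hydride reduction at one aldehyde, then six-membered cyclic iminium formation and reduction at the other) should close the N-methylpiperidine through N2–C1 and N2–C3 without touching the stereocentres, and N9 cannot compete because its closure onto C3 would give a 1-azabicyclo[2.2.1]heptane.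

Step 11
Reactants: 16 (4aS,9aR)-N1'-tosyl hexacycle
Product: 17 (4aS,9aR)-hexacycle with free indole N1'–H and unsubstituted C3'
Conditions: Mg, MeOH, sonication, rt
Reagents that add atoms: none
Why: Reductive N–S cleavage of the N-sulfonylindole by single-electron transfer from magnesium in methanol should leave the aryl ether, the tertiary amine and the indoline nitrogen untouched.

Step 12
Reactants: 17 (4aS,9aR)-hexacycle with free indole N1'–H and unsubstituted C3'
Product: 18 CNP0318114.2 (target)
Conditions: CH2=NMe2+ I−, MeCN/AcOH, rt; aq NaHCO3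
Reagents that add atoms: Eschenmoser's salt (dimethylmethyleneiminium iodide), C=[N+](C)C.[I-]
Why: Mannich aminomethylation (gramine synthesis) with the preformed iminium salt should occur at C3', the most nucleophilic carbon of the N–H indole, while any N-aminomethyl adduct at N1' or N9 is an aminal that reverts on aqueous work-up.

**Compound list**

1 | isatin | O=C1Nc2ccccc2C1=O | starting material
2 | 1-tritylisatin | O=C1C(=O)N(C(c2ccccc2)(c2ccccc2)c2ccccc2)c2ccccc12 | intermediate
3 | allylboronic acid pinacol ester | C=CCB1OC(C)(C)C(C)(C)O1 | starting material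
4 | (S)-3-allyl-3-hydroxy-1-tritylindolin-2-one | O[C@]1(CC=C)C(=O)N(C(c2ccccc2)(c2ccccc2)c2ccccc2)c2ccccc12 | intermediate
5 | 4-fluoro-2-methoxy-1-nitrobenzene | COc1cc(F)ccc1[N+](=O)[O-] | starting material
6 | (S)-3-allyl-3-(3-methoxy-4-nitrophenoxy)-1-tritylindolin-2-one | COc1cc(O[C@]2(CC=C)C(=O)N(C(c3ccccc3)(c3ccccc3)c3ccccc3)c3ccccc32)ccc1[N+](=O)[O-] | intermediate
7 | vinylmagnesium bromide | C=C[Mg]Br | starting material
8 | (S)-3-allyl-3-[(7-methoxy-1H-indol-5-yl)oxy]-1-tritylindolin-2-one | COc1cc(O[C@]2(CC=C)C(=O)N(C(c3ccccc3)(c3ccccc3)c3ccccc3)c3ccccc32)cc2cc[nH]c12 | intermediate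
9 | (S)-3-allyl-3-[(7-methoxy-1-tosylindol-5-yl)oxy]-1-tritylindolin-2-one | COc1cc(O[C@]2(CC=C)C(=O)N(C(c3ccccc3)(c3ccccc3)c3ccccc3)c3ccccc32)cc2ccn(S(=O)(=O)c3ccc(C)cc3)c12 | intermediate
10 | (S)-3-allyl-3-[(7-methoxy-1-tosylindol-5-yl)oxy]indolin-2-one (key-step precursor) | COc1cc(O[C@]2(CC=C)C(=O)Nc3ccccc32)cc2ccn(S(=O)(=O)c3ccc(C)cc3)c12 | intermediate
11 | (S)-3-allyl-3-[(7-methoxy-1-tosylindol-5-yl)oxy]-3H-indol-2-yl triflate (imidoyl triflate, not isolated) | COc1cc(O[C@]2(CC=C)C(OS(=O)(=O)C(F)(F)F)=Nc3ccccc32)cc2ccn(S(=O)(=O)c3ccc(C)cc3)c12 | intermediate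
12 | (4aS)-4a-allyl C9a=N9 ketimine (key-step product) | COc1cc2c(c3ccn(S(=O)(=O)c4ccc(C)cc4)c13)C1=Nc3ccccc3[C@]1(CC=C)O2 | intermediate
13 | (4aS,9aS)-4a-allyl-9a-vinyl cis-fused indoline | COc1cc2c(c3ccn(S(=O)(=O)c4ccc(C)cc4)c13)[C@]1(C=C)Nc3ccccc3[C@]1(CC=C)O2 | intermediate
14 | (4aS,9aR)-9a-(1,2-dihydroxyethyl)-4a-(2,3-dihydroxypropyl) tetraol, mixture at the two carbinol carbons (not isolated) | COc1cc2c(c3ccn(S(=O)(=O)c4ccc(C)cc4)c13)[C@]1(C(O)CO)Nc3ccccc3[C@]1(CC(O)CO)O2 | intermediate
15 | (4aS,9aS)-9a-formyl-4a-(2-oxoethyl) dialdehyde | COc1cc2c(c3ccn(S(=O)(=O)c4ccc(C)cc4)c13)[C@]1(C=O)Nc3ccccc3[C@]1(CC=O)O2 | intermediate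
16 | (4aS,9aR)-N1'-tosyl hexacycle | COc1cc2c(c3ccn(S(=O)(=O)c4ccc(C)cc4)c13)[C@@]13CN(C)CC[C@]1(O2)c1ccccc1N3 | intermediate
17 | (4aS,9aR)-hexacycle with free N1'–H and unsubstituted C3' | COc1cc2c(c3cc[nH]c13)[C@@]13CN(C)CC[C@]1(O2)c1ccccc1N3 | intermediate
18 | CNP0318114.2, (4aS,9aR) | COc1cc2c(c3c(CN(C)C)c[nH]c13)[C@@]13CN(C)CC[C@]1(O2)c1ccccc1N3 | target

**Step count and risks**

Total step count: 12. Longest linear sequence: 12 steps (1 → 18).

Steps most likely to fail:

1. Step 7. The activated lactam may stall at the imidoyl triflate, closure may go to C6' instead of C4', or the strained ketimine may be lost by hydration. The fallback fixes the position with a halogen and makes the same bond by a Parham cyclisation. It sets out from 5 (with alcohol 4). Bromination of 5 (NBS, H2SO4), where all directing effects converge on the carbon para to the methoxy group, gives 1-bromo-2-fluoro-4-methoxy-5-nitrobenzene F1. SNAr with the sodium alkoxide of 4 gives the bromo nitroaryl ether F2. Bartoli indolisation gives the 4'-bromoindole F3, and tosylation gives the N-tosyl bromide F4. Bromine–lithium exchange (t-BuLi, THF, −95 °C) and 5-exo addition of the aryllithium to the lactam carbonyl give the cis-fused N-trityl carbinolamine F5. TFA in wet CH2Cl2 without silane removes the trityl group and dehydrates the carbinolamine, and the route is rejoined at ketimine 12.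

2. Step 4. With an ortho-methoxy group the nitro group may be consumed by reduction to the aniline instead of indolisation. The fallback builds the pyrrole ring by alkyne cyclisation and sets out from 6. Nitro reduction (Fe, NH4Cl, EtOH/H2O) gives the aniline F6. Iodination ortho to the amino group (NIS, MeCN) gives the o-iodoaniline F7. Sonogashira coupling with trimethylsilylacetylene gives the o-alkynylaniline F8. TBAF in hot THF removes the silyl group and effects the 5-endo cyclisation, and the route is rejoined at indole 8.

3. Step 9. Periodate may over-oxidise through the vicinal N9–H and C1 oxygen (amino-alcohol-type cleavage of the C9a–C1 bond), or the indole C2'=C3' bond may be osmylated. The fallback brings C1 in with its nitrogen, so that no oxygen sits next to N9, and sets out from 12; it also covers a failure of step 8. Aza-Henry addition of nitromethane (MeNO2, catalytic DBU) gives the β-nitroamine F9. Lemieux–Johnson cleavage of the allyl group without base gives the nitro aldehyde F10, which is reduced at once (H2, Raney Ni, MeOH), the amine closing the ring by reductive amination to the N2–H piperidine F11. Reductive methylation (aq HCHO, NaBH(OAc)3) rejoins the route at 16. This detour is kept in reserve because F10 can undergo an intramolecular Henry reaction under base and the aza-Henry addition is reversible.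

**Further compounds**

F1 | step 7 | 1-bromo-2-fluoro-4-methoxy-5-nitrobenzene | COc1cc(F)c(Br)cc1[N+](=O)[O-]
F2 | step 7 | (S)-3-allyl-3-(2-bromo-5-methoxy-4-nitrophenoxy)-1-tritylindolin-2-one | COc1cc(O[C@]2(CC=C)C(=O)N(C(c3ccccc3)(c3ccccc3)c3ccccc3)c3ccccc32)c(Br)cc1[N+](=O)[O-]
F3 | step 7 | (S)-3-allyl-3-[(4-bromo-7-methoxy-1H-indol-5-yl)oxy]-1-tritylindolin-2-one | COc1cc(O[C@]2(CC=C)C(=O)N(C(c3ccccc3)(c3ccccc3)c3ccccc3)c3ccccc32)c(Br)c2cc[nH]c12
F4 | step 7 | (S)-3-allyl-3-[(4-bromo-7-methoxy-1-tosylindol-5-yl)oxy]-1-tritylindolin-2-one | COc1cc(O[C@]2(CC=C)C(=O)N(C(c3ccccc3)(c3ccccc3)c3ccccc3)c3ccccc32)c(Br)c2ccn(S(=O)(=O)c3ccc(C)cc3)c12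
F5 | step 7 | (4aS,9aR)-4a-allyl-9a-hydroxy-9-trityl cis-fused carbinolamine | COc1cc2c(c3ccn(S(=O)(=O)c4ccc(C)cc4)c13)[C@]1(O)N(C(c3ccccc3)(c3ccccc3)c3ccccc3)c3ccccc3[C@]1(CC=C)O2
F6 | step 4 | (S)-3-allyl-3-(4-amino-3-methoxyphenoxy)-1-tritylindolin-2-one | COc1cc(O[C@]2(CC=C)C(=O)N(C(c3ccccc3)(c3ccccc3)c3ccccc3)c3ccccc32)ccc1N
F7 | step 4 | (S)-3-allyl-3-(4-amino-3-iodo-5-methoxyphenoxy)-1-tritylindolin-2-one | COc1cc(O[C@]2(CC=C)C(=O)N(C(c3ccccc3)(c3ccccc3)c3ccccc3)c3ccccc32)cc(I)c1N
F8 | step 4 | (S)-3-allyl-3-[4-amino-3-methoxy-5-(trimethylsilylethynyl)phenoxy]-1-tritylindolin-2-one | COc1cc(O[C@]2(CC=C)C(=O)N(C(c3ccccc3)(c3ccccc3)c3ccccc3)c3ccccc32)cc(C#C[Si](C)(C)C)c1N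
F9 | step 9 | (4aS,9aR)-4a-allyl-9a-(nitromethyl) cis-fused indoline | COc1cc2c(c3ccn(S(=O)(=O)c4ccc(C)cc4)c13)[C@]1(C[N+](=O)[O-])Nc3ccccc3[C@]1(CC=C)O2
F10 | step 9 | (4aS,9aR)-9a-(nitromethyl)-4a-(2-oxoethyl) aldehyde | COc1cc2c(c3ccn(S(=O)(=O)c4ccc(C)cc4)c13)[C@]1(C[N+](=O)[O-])Nc3ccccc3[C@]1(CC=O)O2
F11 | step 9 | (4aS,9aR)-N1'-tosyl hexacycle with N2–H | COc1cc2c(c3ccn(S(=O)(=O)c4ccc(C)cc4)c13)[C@@]13CNCC[C@]1(O2)c1ccccc1N3
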